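Assumption: 5-methoxybenzene-1,3-diol (1) is taken as the commercial starting material. The target 9 has no stereocenter, so no configuration has to be set or kept.

Route in one line: 1 → 2 → (3) → 4 → 5 → (6) → 7 → (8) → 9.

## The problem

The target 9 is an achiral diarylmethane in which two acetophloroglucinol monomethyl ether rings are joined by one sp3 CH2 group, so the whole difficulty lies in connectivity and site selectivity. Numbered from the acetyl-bearing carbon, ring A carries C1 acetyl, C2 OH, C3 bridge CH2, C4 OH, C5 H and C6 OMe. Ring B is hexasubstituted and carries C1' acetyl, C2' OH, C3' CH3, C4' OH, C5' bridge and C6' OMe. The bridge must therefore sit between two hydroxyls on ring A but between a hydroxyl and the methoxy group on ring B. Each O-methyl must sit on a chelated oxygen ortho to acetyl while the more acidic para hydroxyl stays free, which is against the usual order of phenol alkylation. Joining two different acylphloroglucinols through a C1 electrophile gives both homodimers beside the crossed dimer, and the ring A monomer offers two nucleophilic ring carbons. Methylene-bridged acylphloroglucinols scramble in alkali or hot acid by retro-Michael release of a quinone methide (the rottlerone-type change), the free phenols are air-sensitive in base, and a methoxy group ortho to acetyl is cleaved by strong Lewis acids, so the bridge should be made last and near neutrality.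

The feature that makes the key step possible is a hidden identity. Rings A and B carry the same six substituents in the same order (acetyl, OH, carbon substituent, OH, open position, OMe). The bridge carbon is the C3 methyl carbon of the ring A unit, and it is bonded to C5', the only ring carbon of the ring B unit that would otherwise bear hydrogen. Hence 9 equals two molecules of the single acetophenone 7 minus H2.

## Retrosynthesis

**9 to 7 (through 8).** The bond between the bridge carbon and C5' of ring B is cut, not the bond between the bridge and C3 of ring A. The neighbouring cut would leave a ring A nucleophile with two open ring positions and would need two different monomers. The chosen cut leaves ring B as 7, whose only unsubstituted ring carbon is C5, and ring A as the ortho-quinone methide 8, which is 7 minus H2. The precursor is thus one C10 compound instead of a C20 compound, with no crossed-coupling or regiochemical question left. This copies the presumed biosynthesis of such dimers, in which the bridge is thought to arise from a C-methyl group through its quinone methide. The forward reaction must take two electrons and two hydrogens from the C3 methyl and 4-OH of one molecule of 7, avoid one-electron ring coupling, and let a second molecule of 7 trap 8 faster than 9 is oxidized further.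

**7 to 5 (through 6).** The aryl-acetyl bond is cut. The resorcinol 5 has a mirror plane through C2 and C5, so its two unsubstituted ring carbons are equivalent and a single C-acylation can only give 7, with the acetyl flanked by OH and OMe. The neighbouring cuts are worse. O-methylation of the corresponding trihydroxy ketone would have to select the chelated ortho hydroxyl over the para one. C-methylation of a preformed acetophenone would have to choose between two ring carbons. The Hoesch reaction with acetonitrile, through the ketiminium salt 6, needs no strong Lewis acid and stops after one acylation.

**5 to 4 to 2 to 1 (through 3).** The C2-CH3 bond is cut. In the bis(methoxymethyl) ether 2 the two acetal groups protect the phenols and together direct lithiation to the carbon between them, giving aryllithium 3, which is methylated to 4. Acid methanolysis of 4 releases 5, and 2 comes from commercial 1 in one step. The forward reaction needs metalation between the two acetal oxygens in preference to the two positions flanked by one acetal oxygen and the methoxy group.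

## Roads not taken

**Alternative 1:** the most obvious plan cuts both bridge bonds and joins 7 with 1-(2,4-dihydroxy-6-methoxyphenyl)ethan-1-one A1 through formaldehyde or a Mannich equivalent.
- Forward key step: acid- or base-mediated condensation of the two phenols with the C1 electrophile.
- Why the chosen plan is better: this needs two monomers and gives homodimers such as the bis-aryl methane A2 from 7. Because A1 has two nucleophilic carbons, it also gives the regioisomeric crossed dimer A3, bridged between OH and OMe. The basic or acidic medium is the one in which the bridged products scramble. The chosen plan has one monomer and one possible site on each partner.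

**Alternative 2:** cut the bridge-ring A bond as aryl anion plus aldehyde and introduce both acetyl groups last.
- Forward key step: aryllithium 3 adds to the aldehyde A4 (from 4 by a second metalation and DMF) to give the diaryl carbinol A5. Ionic hydrogenation with loss of the acetals gives the diarylmethane A6, which is then doubly acetylated.
- Why the chosen plan is better: the regiochemistry is sound, since ring A of A6 has two equivalent open carbons and ring B has one. However, the route is longer, and the final double acylation exposes an electron-rich bis-resorcinol methane to exactly the acidic conditions that cleave and redistribute such bridges.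

**Alternative 3:** build ring B from an open chain in polyketide fashion.
- Forward key step: Claisen cyclization of the triketo ester A7, which carries the ring A benzyl group at C2 and a methyl at C4, to give the acylphloroglucinol A8.
- Why the chosen plan is better: A8 has three free hydroxyls on ring B, and the one to be methylated is the chelated, most hindered hydroxyl between acetyl and the bridge, in the presence of four other phenols. The chain A7 would take many steps, and the ring A benzyl electrophile would still have to be made regioselectively. The ring construction therefore solves none of the real selectivity problems.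

Key step: step 5

## Steps

Step 1
Reactants: 1 5-methoxybenzene-1,3-diol
Product: 2 1-methoxy-3,5-bis(methoxymethoxy)benzene
Conditions: NaH, MOMCl, DMF, 0 °C to rt
Reagents that add atoms: chloromethyl methyl ether (MOMCl), COCCl
Why: Williamson-type O-alkylation of the two phenoxides with a hard electrophile should give the bis-acetal, which serves both as protecting group and as directing group for the next step.

Step 2
Reactants: 2 1-methoxy-3,5-bis(methoxymethoxy)benzene
Product: 4 5-methoxy-1,3-bis(methoxymethoxy)-2-methylbenzene, via aryllithium 3 (not isolated)
Conditions: n-BuLi, TMEDA, THF, 0 °C; then MeI, -78 °C to rt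
Reagents that add atoms: iodomethane, CI
Why: Directed ortho-metalation; the carbon between the two methoxymethoxy groups is coordinated by two acetal oxygens and should be lithiated in preference to the positions next to the weaker methoxy director, and the aryllithium is then methylated by SN2 reaction with MeI.

Step 3
Reactants: 4 5-methoxy-1,3-bis(methoxymethoxy)-2-methylbenzene
Product: 5 5-methoxy-2-methylbenzene-1,3-diol
Conditions: conc. HCl (cat.), MeOH, 50 °C, under argon
Reagents that add atoms: none
Why: Acid-catalysed transacetalization to methanol cleaves both methoxymethyl ethers while the aryl methyl ether is inert under these conditions.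

Step 4
Reactants: 5 5-methoxy-2-methylbenzene-1,3-diol
Product: 7 1-(2,4-dihydroxy-6-methoxy-3-methylphenyl)ethan-1-one, via ketiminium chloride 6 (not isolated)
Conditions: MeCN, ZnCl2, HCl (g), Et2O, 0 °C; then H2O, reflux
Reagents that add atoms: acetonitrile, CC#N; water, O
Why: Hoesch reaction; the nitrilium electrophile attacks one of the two mirror-related ring carbons between OH and OMe, so only one C-acylation product is possible, the ketiminium salt deactivates the ring against a second acylation, and hydrolysis gives the ketone without a Lewis acid strong enough to cleave the methyl ether.

Step 5
Reactants: 7 1-(2,4-dihydroxy-6-methoxy-3-methylphenyl)ethan-1-one (two molecules; one is oxidized, the other acts as the nucleophile)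
Product: 9 1-{3-[(5-acetyl-2,4-dihydroxy-6-methoxy-3-methylphenyl)methyl]-2,4-dihydroxy-6-methoxyphenyl}ethan-1-one, via ortho-quinone methide 8 (not isolated)
Conditions: DDQ (0.45 equiv, added slowly), 1,4-dioxane, 10 °C to rt, under argon; unchanged 7 recovered
Reagents that add atoms: none
Why: Proposed new method: DDQ should remove hydride from the C3 methyl group of one molecule of 7 through the charge-transfer complex of the electron-rich phenol, and loss of the proton of the neighbouring 4-OH gives the ortho-quinone methide 8, whose exocyclic CH2 is then attacked by C5 of a second molecule of 7 in a vinylogous Michael (Friedel-Crafts-type) addition, after which tautomerization of the dienone restores ring B and gives 9. The closest known reaction types are the DDQ dehydrogenation of ortho-prenyl acylphloroglucinols to 2,2-dimethylchromenes, which passes through the same kind of quinone methide by benzylic hydride loss next to a free phenol, the DDQ-mediated cross-dehydrogenative coupling of benzylic C-H bonds with electron-rich arenes, and the thermal union of acylphloroglucinols with quinone methides released from Mannich bases; new here is a plain aryl methyl group as hydride donor and one compound serving as both partners. No ring is closed and no stereocenter is formed. The site of oxidation is secured because only the C3 methyl lies ortho to a phenolic OH and can become a quinone methide carbon, which the acetyl methyl and the O-methyl cannot, and the site of C-C bond formation is secured because C5 is the only unsubstituted ring carbon of 7, so neither a regioisomer nor a crossed dimer can arise. O-attack of a phenol or of the spent hydroquinone on 8 gives benzyl aryl ethers that can revert to 8, whereas C-attack is made irreversible by rearomatization. The step needs chemoselectivity against one-electron phenol coupling, self-dimerization of 8 and further oxidation of 9 at its bridge or at the ring B methyl, and keeping 7 in excess over DDQ, adding the oxidant slowly and stopping at partial conversion should hold these back.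

## Compound list

1 | 5-methoxybenzene-1,3-diol | COc1cc(O)cc(O)c1 | starting material
2 | 1-methoxy-3,5-bis(methoxymethoxy)benzene | COCOc1cc(OC)cc(OCOC)c1 | intermediate
3 | [4-methoxy-2,6-bis(methoxymethoxy)phenyl]lithium | [Li]c1c(OCOC)cc(OC)cc1OCOC | intermediate
4 | 5-methoxy-1,3-bis(methoxymethoxy)-2-methylbenzene | COCOc1cc(OC)cc(OCOC)c1C | intermediate
5 | 5-methoxy-2-methylbenzene-1,3-diol | COc1cc(O)c(C)c(O)c1 | intermediate
6 | 1-(2,4-dihydroxy-6-methoxy-3-methylphenyl)ethan-1-iminium chloride | CC(=[NH2+])c1c(O)c(C)c(O)cc1OC.[Cl-] | intermediate
7 | 1-(2,4-dihydroxy-6-methoxy-3-methylphenyl)ethan-1-one | CC(=O)c1c(O)c(C)c(O)cc1OC | intermediate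
8 | 4-acetyl-5-hydroxy-3-methoxy-6-methylidenecyclohexa-2,4-dien-1-one | C=C1C(=O)C=C(OC)C(C(C)=O)=C1O | intermediate
9 | 1-{3-[(5-acetyl-2,4-dihydroxy-6-methoxy-3-methylphenyl)methyl]-2,4-dihydroxy-6-methoxyphenyl}ethan-1-one | COc1cc(O)c(Cc2c(O)c(C)c(O)c(C(C)=O)c2OC)c(O)c1C(C)=O | target

## Step count and least certain steps

Total steps: 5. Longest linear sequence: 5.

**Step 5 (key step, proposed new method).**
- What may go wrong: hydride loss from a plain aryl methyl group is slower than from a prenyl CH2, so one-electron oxidation of the phenol and radical coupling through ring carbon or oxygen may compete. The quinone methide may dimerize by hetero-Diels-Alder reaction or be intercepted by addition of the phenol to the quinone oxidant. The product may be oxidized further at its doubly benzylic bridge or at the remaining ring B methyl, leading to chain extension to oligomers.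
- Fallback (known chemistry, no oxidant in the coupling): it sets out from 7 and returns at 9. Acetylation of both phenols (Ac2O, pyridine) should give 4-acetyl-5-methoxy-2-methyl-1,3-phenylene diacetate F1. Wohl-Ziegler bromination of its aryl methyl group (NBS, AIBN, PhCF3, reflux) should give 4-acetyl-2-(bromomethyl)-5-methoxy-1,3-phenylene diacetate F2. F2 is then added to an excess of 7 with K2CO3 in MeOH at 0 °C. Methanolysis of the aryl acetates frees the phenoxide, which expels bromide to give the same quinone methide 8, and 8 is trapped at C5 of 7 to give 9. The single-monomer logic and the fixed regiochemistry are kept.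

**Step 2.**
- What may go wrong: incomplete site selectivity of the metalation, with lithiation also at the two positions flanked by one acetal oxygen and the methoxy group, giving an inseparable isomeric methylation product.
- Fallback: it sets out from 1 and returns at 5, with a directing group of a higher class and a reductive unmasking. Carbamoylation (ClCONEt2, K2CO3, MeCN, reflux) should give 5-methoxy-1,3-phenylene bis(N,N-diethylcarbamate) F3. Carbamate-directed ortho-metalation between the two carbamates (s-BuLi, TMEDA, THF, -78 °C, kept cold to avoid anionic Fries migration) and MeI should give 5-methoxy-2-methyl-1,3-phenylene bis(N,N-diethylcarbamate) F4. Reduction with LiAlH4 in THF at reflux releases 5.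

**Step 4.**
- What may go wrong: slow C-acylation with competing O-imidate formation, or incomplete hydrolysis of the ketiminium salt, on a ring that is hindered on both sides of the reacting carbon.
- Fallback: it sets out from 4 and returns at 7, replacing electrophilic substitution by a second directed metalation. Treatment of 4 with n-BuLi and TMEDA in THF at 0 °C should lithiate one of the two equivalent ring carbons between an acetal oxygen and the methoxy group. Acylation with N-methoxy-N-methylacetamide should give 1-[6-methoxy-2,4-bis(methoxymethoxy)-3-methylphenyl]ethan-1-one F5, and catalytic HCl in MeOH at 50 °C then gives 7.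

## Further compounds

F1 | step 5 | 4-acetyl-5-methoxy-2-methyl-1,3-phenylene diacetate | CC(=O)Oc1cc(OC)c(C(C)=O)c(OC(C)=O)c1C
F2 | step 5 | 4-acetyl-2-(bromomethyl)-5-methoxy-1,3-phenylene diacetate | CC(=O)Oc1cc(OC)c(C(C)=O)c(OC(C)=O)c1CBr
F3 | step 2 | 5-methoxy-1,3-phenylene bis(N,N-diethylcarbamate) | CCN(CC)C(=O)Oc1cc(OC)cc(OC(=O)N(CC)CC)c1
F4 | step 2 | 5-methoxy-2-methyl-1,3-phenylene bis(N,N-diethylcarbamate) | CCN(CC)C(=O)Oc1cc(OC)cc(OC(=O)N(CC)CC)c1C
F5 | step 4 | 1-[6-methoxy-2,4-bis(methoxymethoxy)-3-methylphenyl]ethan-1-one | COCOc1cc(OC)c(C(C)=O)c(OCOC)c1C
A1 | alternative 1 | 1-(2,4-dihydroxy-6-methoxyphenyl)ethan-1-one | CC(=O)c1c(O)cc(O)cc1OC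
A2 | alternative 1 | bis(5-acetyl-2,4-dihydroxy-6-methoxy-3-methylphenyl)methane | COc1c(Cc2c(O)c(C)c(O)c(C(C)=O)c2OC)c(O)c(C)c(O)c1C(C)=O
A3 | alternative 1 | 1-{5-[(3-acetyl-4,6-dihydroxy-2-methoxyphenyl)methyl]-2,4-dihydroxy-6-methoxy-3-methylphenyl}ethan-1-one | COc1c(Cc2c(O)c(C)c(O)c(C(C)=O)c2OC)c(O)cc(O)c1C(C)=O
A4 | alternative 2 | 6-methoxy-2,4-bis(methoxymethoxy)-3-methylbenzaldehyde | COCOc1cc(OC)c(C=O)c(OCOC)c1C
A5 | alternative 2 | [4-methoxy-2,6-bis(methoxymethoxy)phenyl][6-methoxy-2,4-bis(methoxymethoxy)-3-methylphenyl]methanol | COCOc1cc(OC)c(C(O)c2c(OCOC)cc(OC)cc2OCOC)c(OCOC)c1C
A6 | alternative 2 | 4-[(2,6-dihydroxy-4-methoxyphenyl)methyl]-5-methoxy-2-methylbenzene-1,3-diol | COc1cc(O)c(Cc2c(OC)cc(O)c(C)c2O)c(O)c1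
A7 | alternative 3 | methyl 2-[(3-acetyl-2,6-dihydroxy-4-methoxyphenyl)methyl]-4-methyl-3,5,7-trioxooctanoate | COC(=O)C(Cc1c(O)cc(OC)c(C(C)=O)c1O)C(=O)C(C)C(=O)CC(C)=O
A8 | alternative 3 | 1-{3-[(3-acetyl-2,4,6-trihydroxy-5-methylphenyl)methyl]-2,4-dihydroxy-6-methoxyphenyl}ethan-1-one | COc1cc(O)c(Cc2c(O)c(C)c(O)c(C(C)=O)c2O)c(O)c1C(C)=O
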